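## Structural features

Ainsliadimer A (C30H34O7) consists of two guaianolide halves of the same absolute configuration. Each half is a cis-fused cyclopentane–cycloheptane (H-1 and H-5 α) with a trans-fused α-methylene-γ-butyrolactone (H-6 β, H-7 α) and a C10=C14 exocyclic methylene group. The halves are held together by a central cyclopentane made of C3, C4 and C15 of the diol half and C15′ and C4′ of the ketone half. This ring is cis-fused to the unprimed cyclopentane along C3–C4 and spiro-linked to the primed cyclopentanone at C4′. Eight of the eleven stereocentres (C1, C5, C6, C7 and C1′, C5′, C6′, C7′) are those of the monomer. The quaternary C4′ (C3 α, C15′ β) and the tertiary carbinols C3 and C4 (both OH α) stand in a row, flanked by C5 and C5′. The fragile groups are the two α-methylene lactones (Michael and radical acceptors), the two 1,1-disubstituted alkenes (acid-induced migration), the β-hydroxy ketone C3(OH)–C4′–C3′=O (retro-aldol) and the ditertiary cis-diol (pinacol shift). The real difficulty is the row C4′–C3–C4 of fully substituted carbons together with two dissonant bonds: C15–C15′ joins two carbons that are each the electrophilic β carbon of an α-methylene ketone, and O–C4 puts oxygen on an α carbon. The key step exploits a hidden twofold symmetry of the central ring: once the oxygen on C4 is removed and C3–C4′ is cut, C3–C4–C15 and C3′–C4′–C15′ become the same enolate unit, joined tail to tail through C15–C15′.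

## Logic of the disconnections

**9 from 8.** No skeletal bond is cut. The C11=C13 and C11′=C13′ double bonds of 9 are traced back to the C13–S/C11–H and C13′–S/C11′–H bonds of 8. The cut is made there because these two acceptors would compete in any reductive union of the halves. The gain is that every earlier intermediate holds at most one kind of electrophilic alkene. The forward step must expel two sulfinate ions with a base under which the β-hydroxy ketone sits at its thermodynamic resting point.

**8 from 5 (key disconnection).** The C3–C4′ bond and the C4–O bond are cut together. This removes the central ring, all three new stereocentres and the only difference between the halves, so 5 is C2-symmetric with two homotopic enol silanes. In one sentence: mono-epoxidation of C2-symmetric 5 releases an oxocarbenium ion at C3 that the untouched enol silane captures through C4′. The forward step must deliver one oxygen atom to the α face of one enol silane. It must also form the C–C bond faster than a second oxidation can occur.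

**5 from 4.** The C15–C15′ bond in the middle of 5 is cut to give two molecules of 4. Both carbons are electrophilic in 4, so the union needs a two-electron reduction that reverses the polarity at C15, with both oxygens caught by silicon. The gain is a halving of the molecule, and no stereocentre is at stake. The forward step must couple tail to tail and must leave the lactones, sulfones and C10=C14 alkenes alone.

**4 from 3.** The C3=O π bond is traced back to the C3–H and O–H bonds of 3. The labile α-methylene ketone then exists only immediately before its use. The forward step must be base-free, so that C4=C15 does not move into the ring and the sulfone is not expelled.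

**3 from 2.** The C13–S bond is cut. At this oxidation level C11=C13 is the only acceptor in the molecule, so the mask can be placed without any selectivity problem. The forward step needs a soft nucleophile that survives all later oxidants.

**2 from 1.** The C3–O bond is cut, which leads to 1 with eight of the eleven stereocentres of 9 (four per half) already in place. The forward step must pick the C3 methylene among the allylic positions of 1.

## Other disconnections considered

**Alternative 1:** This is the first plan that comes to mind.
- **Cut:** retro-aldol cut of C3–C4′, then retro-hetero-Diels–Alder cut of C15–C15′ and O–C4.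
- **Forward:** two molecules of dehydrozaluzanin C A1 combine, one as the heterodiene O=C3′–C4′=C15′ and one as the dienophile C4=C15, to give the spiro-dihydropyran A2. Hydrolysis of its enol ether gives the hydroxy diketone A3, and base closes C3–C4′.
- **Ground for preferring the chosen plan:** the plan is short, but the union itself has to create the C4 stereocentre in an intermolecular transition state. There, periselectivity (C11=C13 as rival dienophile, the dienol of A1 as rival carbodiene), regiochemistry and two facial choices must all be right at once without a directing element. Ring closure then needs two further operations through A3, an α-ketol open to acyl shift. In the chosen plan the intermolecular event creates no stereocentre, and C4, C3 and C4′ are set together in one intramolecular step. Alternative 1 is also the sentence most chemists would write first, so it is kept only as a safety net.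

**Alternative 2:**
- **Cut:** C15–C15′ and C3–C4′ at once, a [3+2] union of two different monomers.
- **Forward:** the epoxy ketone A4 is opened to the primary iodide A5. The C15 radical from A5 adds to C15′ of A1, and the resulting enolate closes on C3=O.
- **Ground for preferring the chosen plan:**
  - It needs two monomers at two oxidation levels, hence three extra steps.
  - The primary β-keto radical can undergo a 1,2-acyl shift (Dowd–Beckwith ring expansion) to a tertiary α-silyloxy radical in competition with the bimolecular addition.
  - A nucleophilic alkyl radical hardly distinguishes the enone from the two lactone acceptors.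
  - Under most ways of making a primary radical the adduct radical is quenched by hydrogen transfer and not reduced to an enolate, so ring closure in the same step is not secured.
  - The chosen plan has no free alkyl radical and closes the ring by a closed-shell cascade.

**Alternative 3:**
- **Cut:** C3–C4, the bond shared by the unprimed cyclopentane and the central ring, another union of like polarity.
- **Forward:** transannular pinacol coupling (SmI2) of the cyclooctane-1,5-dione A6 to the cis-diquinane diol.
- **Ground for preferring the chosen plan:**
  - The cis-diol would be set well, but A6 is an eight-membered ring that is fused to a cycloheptane and spiro to the primed half. It is harder to make than the target.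
  - The cut throws away a cyclopentane that the chiral pool supplies for nothing.
  - The reductant would also attack the lactone acceptors.
  - There is no gain in simplicity.

Key step: step 5

Remark: dehydrocostus lactone 1 is taken as a commercial chiral-pool compound (a main constituent of costus root oil). Guaiane numbering is used, unprimed for the diol half and primed for the ketone half.

## Route

Step 1
Reactants: 1 dehydrocostus lactone
Product: 2 3-epizaluzanin C (3α-hydroxydehydrocostus lactone)
Conditions: SeO2 (0.5 equiv), t-BuOOH (2 equiv), CH2Cl2, 0 °C to rt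
Reagents that add atoms: tert-butyl hydroperoxide, CC(C)(C)OO; selenium dioxide (carrier of the oxygen atom), O=[Se]=O
Why: Riley allylic oxidation (ene reaction, then [2,3]-sigmatropic shift): selenium binds the unhindered C15 terminus, takes the α hydrogen of the cyclopentane methylene C3 and returns oxygen to C3 on the same convex α face, so the 3α alcohol should result with C4=C15 restored. The electron-poor C11=C13 is inert, and the configuration at C3 is erased in step 3.

Step 2
Reactants: 2 3-epizaluzanin C
Product: 3 13-phenylsulfonyl-11βH-11,13-dihydro-3-epizaluzanin C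
Conditions: PhSO2Na (1.5 equiv), AcOH (2 equiv), EtOH–H2O, rt
Reagents that add atoms: sodium benzenesulfinate, O=S([O-])c1ccccc1.[Na+]
Why: Sulfa-Michael addition: at the alcohol oxidation level the lactone methylene is the only acceptor in the molecule, so the soft sulfinate adds at C13 alone, and the sulfone is inert to all later oxidants. Protonation of the lactone enolate should give the more stable 11βH epimer (CH2SO2Ph α); this centre is deleted again in step 6.

Step 3
Reactants: 3 13-phenylsulfonyl-11βH-11,13-dihydro-3-epizaluzanin C
Product: 4 13-phenylsulfonyl-11βH-11,13-dihydrodehydrozaluzanin C (3-oxo-4(15)-ene)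
Conditions: Dess–Martin periodinane, CH2Cl2, 0 °C; kept cold and dilute, used at once
Reagents that add atoms: none
Why: Dess–Martin oxidation of a secondary allylic alcohol under base-free conditions, which spare the sulfone (no E1cB), the exocyclic alkenes and C5 (no shift of C4=C15 into the ring). The α-methylene ketone is not stored because it can dimerise thermally.

Step 4
Reactants: 4 13-phenylsulfonyl-11βH-11,13-dihydrodehydrozaluzanin C (two molecules)
Product: 5 C2-symmetric 15,15′-linked dimer as its bis(triethylsilyl enol ether) (3-OSiEt3 and C3=C4 in each half)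
Conditions: NiCl2(dme) (10 mol %), neocuproine (10 mol %), Mn powder (1.5 equiv), Et3SiCl (1.3 equiv), DMF, 0 °C to rt
Reagents that add atoms: chlorotriethylsilane, CC[Si](Cl)(CC)CC
Why: Reductive β,β′-hydrodimerisation of an enone with silyl trapping: zerovalent nickel, the enone and Et3SiCl give an η3-1-(triethylsilyloxy)allyl complex of divalent nickel, two such allyl units couple at their unhindered CH2 termini (C15 and C15′) as in the reductive homocoupling of allyl electrophiles, and Mn returns nickel to the zerovalent state. The fully substituted C3 terminus disfavours head coupling, no stereocentre is formed, both enol geometries are fixed by the rings, and the masked lactones offer no second acceptor.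

Step 5
Reactants: 5 C2-symmetric bis(triethylsilyl enol ether)
Product: 8 13,13′-bis(phenylsulfonyl)-11βH,11′βH-tetrahydroainsliadimer A, via silyloxy epoxide 6 (not isolated), via triethylsilyl ether 7 (not isolated)
Conditions: m-CPBA (1.0 equiv, added over 2 h, no buffer), CH2Cl2, −40 °C; then HF·pyridine, THF, 0 °C
Reagents that add atoms: m-chloroperbenzoic acid, O=C(OO)c1cccc(Cl)c1
Why: Proposed new method: the peracid epoxidises one of the two homotopic tetrasubstituted enol silanes of 5 on its convex α face (the face of H-1 and H-5) to give 6, the acid set free opens the acetal C3–O bond of 6 to a silyl oxocarbenium ion at C3, and the second enol silane, held in reach by C15–C15′, attacks this ion through C4′ and passes its silyl group to the carboxylate to give 7. The closest known reaction types are the Rubottom oxidation, the intramolecular Mukaiyama aldol addition and the opening of glycal epoxides at the acetal carbon by carbon nucleophiles; new is only that the carbon nucleophile intercepts the Rubottom intermediate before silicon migrates from O-3 to O-4. The one ring that closes, the cyclopentane C3–C4–C15–C15′–C4′, does so in the favoured 5-(enolexo)-exo-trig mode. C4 is set by the face of epoxidation, which leaves O-4 α and C15 β. C3 is set by the tether, since C15 stands β on C4 and C4′ can therefore reach only the β face of C3, which gives the cis-fused diquinane with both oxygens α. C4′ is set by the convex α face of the primed hydroazulene, which turns the incoming C3 towards H-5′ and away from C6′. The step needs site selectivity, secured by the much higher nucleophilicity of a tetrasubstituted silyl enol ether over the two C10=C14-type alkenes and the inert sulfones, and it needs mono-oxidation, secured because ring closure consumes the second enol silane, so that slow addition of one equivalent of peracid finds nothing oxidisable in 7. HF·pyridine then cleaves the tertiary silyl ether to give 8.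

Step 6
Reactants: 8 13,13′-bis(phenylsulfonyl)-11βH,11′βH-tetrahydroainsliadimer A
Product: 9 ainsliadimer A
Conditions: DBU (4 equiv), CH2Cl2, 0 °C to rt
Reagents that add atoms: none
Why: Double E1cB elimination of benzenesulfinate from the β-sulfonyl lactones, a standard unmasking of α-methylene lactones that also deletes C11 and C11′ as stereocentres. Under these conditions the β-hydroxy ketone can only equilibrate by retro-aldol and aldol addition, and the cis-diquinane with C3 on the α face of C4′ should be the thermodynamic sink, so material that arrives uncyclised or epimeric at C4′ is funnelled to 9.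

## Compound list

1 | dehydrocostus lactone, (1αH,5αH,6βH,7αH)-guaia-4(15),10(14),11(13)-trien-12,6-olide | C=C1C(=O)O[C@@H]2[C@@H]3[C@@H](CCC3=C)C(=C)CC[C@@H]12 | starting material
2 | 3-epizaluzanin C (3α-hydroxy derivative of 1) | C=C1C(=O)O[C@@H]2[C@@H]3[C@@H](C[C@@H](O)C3=C)C(=C)CC[C@@H]12 | intermediate
3 | 13-phenylsulfonyl-11βH-11,13-dihydro-3-epizaluzanin C | O=S(=O)(c1ccccc1)C[C@@H]1C(=O)O[C@@H]2[C@@H]3[C@@H](C[C@@H](O)C3=C)C(=C)CC[C@@H]12 | intermediate
4 | 13-phenylsulfonyl-11βH-11,13-dihydrodehydrozaluzanin C | O=S(=O)(c1ccccc1)C[C@@H]1C(=O)O[C@@H]2[C@@H]3[C@@H](CC(=O)C3=C)C(=C)CC[C@@H]12 | intermediate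
5 | C2-symmetric 15,15′-linked dimer of 4 as bis(triethylsilyl enol ether) | O=S(=O)(c1ccccc1)C[C@@H]1C(=O)O[C@@H]2[C@@H]3[C@@H](CC(O[Si](CC)(CC)CC)=C3CCC4=C(O[Si](CC)(CC)CC)C[C@H]5C(=C)CC[C@H]6[C@H](CS(=O)(=O)c7ccccc7)C(=O)O[C@@H]6[C@H]54)C(=C)CC[C@@H]12 | intermediate
6 | 3α,4α-epoxide of one enol silane of 5 (silyloxy epoxide) | O=S(=O)(c1ccccc1)C[C@@H]1C(=O)O[C@@H]2[C@@H]3[C@@H](C[C@@]8(O[Si](CC)(CC)CC)O[C@@]38CCC4=C(O[Si](CC)(CC)CC)C[C@H]5C(=C)CC[C@H]6[C@H](CS(=O)(=O)c7ccccc7)C(=O)O[C@@H]6[C@H]54)C(=C)CC[C@@H]12 | intermediate
7 | 3-O-triethylsilyl ether of 8 | O=S(=O)(c1ccccc1)C[C@@H]1C(=O)O[C@@H]2[C@@H]3[C@@H](C[C@@]4(O[Si](CC)(CC)CC)[C@]3(O)CC[C@]43C(=O)C[C@H]4C(=C)CC[C@H]5[C@H](CS(=O)(=O)c6ccccc6)C(=O)O[C@@H]5[C@H]43)C(=C)CC[C@@H]12 | intermediate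
8 | 13,13′-bis(phenylsulfonyl)-11βH,11′βH-tetrahydroainsliadimer A | O=S(=O)(c1ccccc1)C[C@@H]1C(=O)O[C@@H]2[C@@H]3[C@@H](C[C@@]4(O)[C@]3(O)CC[C@]43C(=O)C[C@H]4C(=C)CC[C@H]5[C@H](CS(=O)(=O)c6ccccc6)C(=O)O[C@@H]5[C@H]43)C(=C)CC[C@@H]12 | intermediate
9 | ainsliadimer A | C=C1C(=O)O[C@@H]2[C@@H]3[C@@H](C[C@@]4(O)[C@]3(O)CC[C@]43C(=O)C[C@H]4C(=C)CC[C@H]5C(=C)C(=O)O[C@@H]5[C@H]43)C(=C)CC[C@@H]12 | target

## Step count and least certain steps

Total step count: 6. Longest linear sequence: 6 steps from 1 (the route is linear; 4 enters step 4 twice).

**Step 5 (key step).**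
- **Risk:** migration of silicon from O-3 to O-4 (the normal Rubottom course) or protodesilylation may outrun C–C bond formation. The second enol silane would then stay exposed, and oxidation of both halves would become a statistical matter. Facial selectivity at C4′ under kinetic control may also be incomplete, although step 6 can correct that.
- **Fallback (known chemistry):** it sets out from 3 and 4 and comes back at 8. It installs O-4 before the union, so no desymmetrisation is needed. Hydroxyl-directed epoxidation of 3 (VO(acac)2, t-BuOOH) on the face of the 3α hydroxyl gives the epoxy alcohol F1. Dess–Martin oxidation gives the epoxy ketone F2. Me3SiI opens the spiro-epoxide at the primary C15 to give the iodo silyl ether F3. Nickel-catalysed reductive conjugate addition of this primary iodide to 4 (NiCl2(dme), a terpyridine ligand, Mn, Et3SiCl, DMF) gives the cross-coupled silyl enol ether F4. A TiCl4-promoted intramolecular Mukaiyama aldol addition gives the trimethylsilyl ether F5, and HF·pyridine gives 8.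

**Step 4.**
- **Risk:** coupling through the carbonyl carbon or head to tail, plain 1,4-reduction by adventitious proton sources, thermal self-dimerisation of the enone before it reaches nickel, and migration of the exocyclic alkenes induced by nickel hydrides.
- **Fallback:** it sets out from 4 and comes back at 9, and it lets the thermal pathway make the union. Hetero-Diels–Alder dimerisation of concentrated 4 with a hydrogen-bond donor gives the spiro-dihydropyran F6. Aqueous acid hydrolyses its enol ether to the hydroxy diketone F7. DBU then effects the aldol closure and both sulfinate eliminations to give 9.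

**Step 6.**
- **Risk:** retro-aldol opening followed by acyl shift of the α-ketol, re-addition of sulfinate to the freshly released acceptors, and base-induced oligomerisation of the product.
- **Fallback:** it sets out from 5 and comes back at 9, and it moves the unmasking ahead of the base-sensitive aldol. DBU acts on 5, whose enol silanes tolerate the amidine, to give the unmasked bis(enol silane) F8. The peracid cascade of step 5, to which α-methylene lactones are inert, gives the triethylsilyl ether F9, and HF·pyridine gives 9.

**Step 1.**
- **Risk:** competing allylic oxidation next to C10=C14 (at C9 or C1), over-oxidation, and double oxidation.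
- **Fallback:** it sets out from 1 and comes back at 4, replacing the reagent by an enzyme. An engineered cytochrome P450 monooxygenase with NADPH recycling hydroxylates the allylic C3 position. Either 2 or its epimer zaluzanin C F10 is acceptable. Sulfinate addition to F10 gives the epimeric sulfone alcohol F11, and Dess–Martin oxidation of F11 gives 4.

## Further compounds

F1 | step 5 | 4α,15-epoxy-3α-hydroxy sulfone (epoxy alcohol) | O=S(=O)(c1ccccc1)C[C@@H]1C(=O)O[C@@H]2[C@@H]3[C@@H](C[C@@H](O)[C@]34CO4)C(=C)CC[C@@H]12
F2 | step 5 | 4α,15-epoxy-3-oxo sulfone (epoxy ketone) | O=S(=O)(c1ccccc1)C[C@@H]1C(=O)O[C@@H]2[C@@H]3[C@@H](CC(=O)[C@]34CO4)C(=C)CC[C@@H]12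
F3 | step 5 | 15-iodo-4α-trimethylsilyloxy-3-oxo sulfone (iodo silyl ether) | O=S(=O)(c1ccccc1)C[C@@H]1C(=O)O[C@@H]2[C@@H]3[C@@H](CC(=O)[C@]3(O[Si](C)(C)C)CI)C(=C)CC[C@@H]12
F4 | step 5 | 15,15′-linked 4α-trimethylsilyloxy ketone / 3′-triethylsilyl enol ether | O=S(=O)(c1ccccc1)C[C@@H]1C(=O)O[C@@H]2[C@@H]3[C@@H](CC(=O)[C@]3(O[Si](C)(C)C)CCC4=C(O[Si](CC)(CC)CC)C[C@H]5C(=C)CC[C@H]6[C@H](CS(=O)(=O)c7ccccc7)C(=O)O[C@@H]6[C@H]54)C(=C)CC[C@@H]12
F5 | step 5 | 4-O-trimethylsilyl ether of 8 | O=S(=O)(c1ccccc1)C[C@@H]1C(=O)O[C@@H]2[C@@H]3[C@@H](C[C@@]4(O)[C@]3(O[Si](C)(C)C)CC[C@]43C(=O)C[C@H]4C(=C)CC[C@H]5[C@H](CS(=O)(=O)c6ccccc6)C(=O)O[C@@H]5[C@H]43)C(=C)CC[C@@H]12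
F6 | step 4 | spiro-dihydropyran dimer of 4 | O=S(=O)(c1ccccc1)C[C@@H]1C(=O)O[C@@H]2[C@@H]3[C@@H](CC(=O)[C@]34CCC5=C(O4)C[C@H]6C(=C)CC[C@H]7[C@H](CS(=O)(=O)c8ccccc8)C(=O)O[C@@H]7[C@H]65)C(=C)CC[C@@H]12
F7 | step 4 | 4α-hydroxy-3,3′-diketone bis-sulfone (hydroxy diketone) | O=S(=O)(c1ccccc1)C[C@@H]1C(=O)O[C@@H]2[C@@H]3[C@@H](CC(=O)[C@]3(O)CC[C@H]5C(=O)C[C@H]6C(=C)CC[C@H]7[C@H](CS(=O)(=O)c8ccccc8)C(=O)O[C@@H]7[C@H]65)C(=C)CC[C@@H]12
F8 | step 6 | unmasked C2-symmetric bis(triethylsilyl enol ether) | C=C1C(=O)O[C@@H]2[C@@H]3[C@@H](CC(O[Si](CC)(CC)CC)=C3CCC4=C(O[Si](CC)(CC)CC)C[C@H]5C(=C)CC[C@H]6C(=C)C(=O)O[C@@H]6[C@H]54)C(=C)CC[C@@H]12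
F9 | step 6 | 3-O-triethylsilyl ainsliadimer A | C=C1C(=O)O[C@@H]2[C@@H]3[C@@H](C[C@@]4(O[Si](CC)(CC)CC)[C@]3(O)CC[C@]43C(=O)C[C@H]4C(=C)CC[C@H]5C(=C)C(=O)O[C@@H]5[C@H]43)C(=C)CC[C@@H]12
F10 | step 1 | zaluzanin C (3β-hydroxydehydrocostus lactone) | C=C1C(=O)O[C@@H]2[C@@H]3[C@@H](C[C@H](O)C3=C)C(=C)CC[C@@H]12
F11 | step 1 | 13-phenylsulfonyl-11βH-11,13-dihydrozaluzanin C | O=S(=O)(c1ccccc1)C[C@@H]1C(=O)O[C@@H]2[C@@H]3[C@@H](C[C@H](O)C3=C)C(=C)CC[C@@H]12
A1 | alternative 1 | dehydrozaluzanin C | C=C1C(=O)O[C@@H]2[C@@H]3[C@@H](CC(=O)C3=C)C(=C)CC[C@@H]12
A2 | alternative 1 | spiro-dihydropyran dimer of A1 | C=C1C(=O)O[C@@H]2[C@@H]3[C@@H](CC(=O)[C@]34CCC5=C(O4)C[C@H]6C(=C)CC[C@H]7C(=C)C(=O)O[C@@H]7[C@H]65)C(=C)CC[C@@H]12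
A3 | alternative 1 | 4α-hydroxy-3,3′-diketone (hydroxy diketone) | C=C1C(=O)O[C@@H]2[C@@H]3[C@@H](CC(=O)[C@]3(O)CC[C@H]5C(=O)C[C@H]6C(=C)CC[C@H]7C(=C)C(=O)O[C@@H]7[C@H]65)C(=C)CC[C@@H]12
A4 | alternative 2 | 4α,15-epoxydehydrozaluzanin C (epoxy ketone) | C=C1C(=O)O[C@@H]2[C@@H]3[C@@H](CC(=O)[C@]34CO4)C(=C)CC[C@@H]12
A5 | alternative 2 | 15-iodo-4α-trimethylsilyloxy-3-oxoguaia-10(14),11(13)-dien-12,6-olide | C=C1C(=O)O[C@@H]2[C@@H]3[C@@H](CC(=O)[C@]3(O[Si](C)(C)C)CI)C(=C)CC[C@@H]12
A6 | alternative 3 | 3,4-seco cyclooctane-1,5-dione | C=C1C(=O)O[C@@H]2[C@@H]3[C@@H](CC(=O)[C@]4(CCC3=O)C(=O)C[C@H]5C(=C)CC[C@H]6C(=C)C(=O)O[C@@H]6[C@H]54)C(=C)CC[C@@H]12
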